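## Retrosynthetic overview

1. Target 18 ⇐ macrocyclic 4Z-olefin 16: both epoxide C–O bonds are made last, by oxygen transfer across the ring from the C1 ketone (as its dioxirane). This is the key step and it is new.
2. 16 ⇐ acyclic diene 15 by ring-closing metathesis at C4=C5. Ring order: butenolide first, ten-membered carbocycle second, epoxide last.
3. 15 ⇐ iodobutenolide 7 + keto aldehyde 13 by asymmetric Ni/Cr alkenylation (C7–C8, sets C8), then esterification with 3-methylbut-2-enoic acid.
4. 7 ⇐ (E)-but-2-enal + methyl propiolate: asymmetric alkynylation (sets C6), then iodo-aldol/lactonisation (butenolide ring, C13).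
5. 13 ⇐ (S)-α-methyl-γ-butyrolactone (C10 by asymmetric hydrogenation of α-methylene-γ-butyrolactone) + 3-methylbut-3-enyl Grignard reagent.

Numbering: positions are in germacrane numbering (C1 ketone, C4/C5 epoxide, C6 lactone carbinol, C7=C11 butenolide olefin, C8 ester carbinol, C10 methyl-bearing carbon, C12 lactone carbonyl, C13 acetoxymethyl carbon).

Assumption: the ligand antipodes named [(R,R)-ProPhenol, (R)-BINAP, (S)-oxazoline–sulfonamide] are assigned by analogy with simple substrates; if the observed sense is opposite, the mirror-image ligand is used.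

## Route

Step 1
Reactants: 1 (E)-but-2-enal; 2 methyl prop-2-ynoate
Product: 4 methyl (4S,5E)-4-hydroxyhept-5-en-2-ynoate, via zinc acetylide 3 (not isolated)
Conditions: Me2Zn (3 equiv), (R,R)-ProPhenol (10 mol %), toluene, 0 °C
Reagents that add atoms: none
Why: Zinc–ProPhenol catalysed asymmetric alkynylation of an enal, in which the dinuclear zinc catalyst delivers the alkynylzinc to one aldehyde face and so sets C6 (4S here; the same spatial arrangement is 6R in the target).

Step 2
Reactants: 4 methyl (4S,5E)-4-hydroxyhept-5-en-2-ynoate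
Product: 6 (5S)-3-(hydroxymethyl)-4-iodo-5-[(E)-prop-1-en-1-yl]furan-2(5H)-one, via iodo diol ester 5 (not isolated)
Conditions: MeMgBr (1.0 equiv), CH2Cl2–Et2O, −40 °C; then MgI2 (1.5 equiv), (CH2O)n, 0 °C to rt
Reagents that add atoms: magnesium diiodide [Mg+2].[I-].[I-]; formaldehyde (from paraformaldehyde) C=O
Why: Iodo-aldol (halo Baylis–Hillman type) reaction in which iodide adds 1,4 to the magnesium-activated ynoate, the allenolate is hydroxymethylated at C11, and the geometry with the C6 alkoxide cis to the ester lactonises (the other isomer is funnelled through iodide addition–elimination), the C6–O bond never being broken.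

Step 3
Reactants: 6 (5S)-3-(hydroxymethyl)-4-iodo-5-[(E)-prop-1-en-1-yl]furan-2(5H)-one
Product: 7 [(5S)-4-iodo-2-oxo-5-[(E)-prop-1-en-1-yl]-2,5-dihydrofuran-3-yl]methyl acetate
Conditions: Ac2O, pyridine, CH2Cl2, 0 °C
Reagents that add atoms: acetic anhydride CC(=O)OC(C)=O
Why: O-acetylation of the primary allylic alcohol under weakly basic conditions that leave the acidic C6–H and the vinyl iodide alone.

Step 4
Reactants: 8 3-methylideneoxolan-2-one
Product: 9 (3S)-3-methyloxolan-2-one
Conditions: H2 (50 atm), Ru(OAc)2[(R)-BINAP] (0.5 mol %), CH2Cl2, 50 °C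
Reagents that add atoms: none
Why: Noyori-type asymmetric hydrogenation of the exocyclic olefin of an α-methylene lactone, the lactone carbonyl binding to ruthenium so that hydrogen is delivered to one face and C10 is set as S.

Step 5
Reactants: 9 (3S)-3-methyloxolan-2-one; 10 4-bromo-2-methylbut-1-ene
Product: 12 (3S)-1-hydroxy-3,7-dimethyloct-7-en-4-one, via Grignard reagent 11 (not isolated)
Conditions: 10, Mg, THF, rt; then added to 9, THF, −78 °C
Reagents that add atoms: none
Why: Grignard mono-addition to a γ-lactone, where the magnesium hemiketal alkoxide persists at −78 °C and opens to the γ-hydroxy ketone only on quench, so over-addition and enolisation at C10 are avoided.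

Step 6
Reactants: 12 (3S)-1-hydroxy-3,7-dimethyloct-7-en-4-one
Product: 13 (3S)-3,7-dimethyl-4-oxooct-7-enal
Conditions: TEMPO (10 mol %), PhI(OAc)2 (1.1 equiv), CH2Cl2, rt
Reagents that add atoms: none
Why: Oxoammonium (TEMPO) oxidation, selective for the primary alcohol and non-basic, so the C10 stereocentre next to the ketone is kept.

Step 7
Reactants: 7 [(5S)-4-iodo-2-oxo-5-[(E)-prop-1-en-1-yl]-2,5-dihydrofuran-3-yl]methyl acetate; 13 (3S)-3,7-dimethyl-4-oxooct-7-enal
Product: 14 [(5S)-4-[(1R,3S)-1-hydroxy-3,7-dimethyl-4-oxooct-7-en-1-yl]-2-oxo-5-[(E)-prop-1-en-1-yl]-2,5-dihydrofuran-3-yl]methyl acetate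
Conditions: CrCl2 (4 equiv), NiCl2 (1 mol %), (S)-oxazoline–sulfonamide ligand (4.4 equiv), Et3N (4.4 equiv), THF, rt
Reagents that add atoms: none
Why: Asymmetric Nozaki–Hiyama–Kishi reaction in which zerovalent nickel inserts into the activated C–I bond, the alkenyl group passes to trivalent chromium held by the chiral sulfonamide, and this adds only to the aldehyde (ketone, esters and lactone are inert) on the face that gives the 8R alcohol.

Step 8
Reactants: 14 [(5S)-4-[(1R,3S)-1-hydroxy-3,7-dimethyl-4-oxooct-7-en-1-yl]-2-oxo-5-[(E)-prop-1-en-1-yl]-2,5-dihydrofuran-3-yl]methyl acetate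
Product: 15 (1R,3S)-1-[(2S)-4-(acetoxymethyl)-5-oxo-2-[(E)-prop-1-en-1-yl]-2,5-dihydrofuran-3-yl]-3,7-dimethyl-4-oxooct-7-en-1-yl 3-methylbut-2-enoate
Conditions: 3-methylbut-2-enoic acid, DCC, DMAP (5 mol %), CH2Cl2, 0 °C
Reagents that add atoms: 3-methylbut-2-enoic acid CC(C)=CC(=O)O
Why: Steglich esterification, which acylates the C8 oxygen without breaking the C8–O bond (configuration retained) and, run cold and at once, forestalls lactone migration from O6 to O8.

Step 9
Reactants: 15 (1R,3S)-1-[(2S)-4-(acetoxymethyl)-5-oxo-2-[(E)-prop-1-en-1-yl]-2,5-dihydrofuran-3-yl]-3,7-dimethyl-4-oxooct-7-en-1-yl 3-methylbut-2-enoate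
Product: 16 (4Z,6S,8R,10S)-13-acetoxy-8-(3-methylbut-2-enoyloxy)-1-oxogermacra-4,7(11)-dien-12,6-olide
Conditions: second-generation Hoveyda–Grubbs catalyst RuCl2(H2IMes)(=CH-C6H4-2-OiPr) (15 mol %), 1,4-benzoquinone (30 mol %), toluene (0.5 mM), 100 °C
Reagents that add atoms: none
Why: Ring-closing metathesis between the propenyl group and the 1,1-disubstituted olefin with loss of propene, the ten-membered ring accepting only the ring-cis (4Z) trisubstituted olefin while the conjugated and tetrasubstituted olefins stay out of the reaction.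

Step 10
Reactants: 16 (4Z,6S,8R,10S)-13-acetoxy-8-(3-methylbut-2-enoyloxy)-1-oxogermacra-4,7(11)-dien-12,6-olide
Product: 18 (4S,5R,6R,8R,10S)-13-acetoxy-4,5-epoxy-8-(3-methylbut-2-enoyloxy)-1-oxogermacr-7(11)-en-12,6-olide, via dioxirane 17 (not isolated)
Conditions: KHSO5 (as Oxone, 1.5 equiv), KHCO3, MeCN–aq. Na2EDTA, 0 °C, 2 mM in 16
Reagents that add atoms: potassium peroxymonosulfate [K+].[O-]S(=O)(=O)OO
Why: Proposed new method: KHSO5 adds to the C1 ketone and closes to the spiro dioxirane 17, whose peroxide oxygen lies over the inner face of the C4=C5 olefin (the face spanned by the C2–C3 bridge and anti to the C6 lactone oxygen, which external peracids are not expected to reach) and is transferred through a spiro transition state to give the cis (4S,5R) epoxide while returning the ketone; the closest known reactions are ketone-catalysed dioxirane (Shi-type) epoxidation and the intramolecular epoxidation of open-chain unsaturated ketones by their own in situ dioxiranes.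

## Compound list

1 | (E)-but-2-enal (crotonaldehyde) | C/C=C/C=O | starting material
2 | methyl prop-2-ynoate (methyl propiolate) | C#CC(=O)OC | starting material
3 | methyl 3-(methylzincio)prop-2-ynoate (zinc acetylide) | COC(=O)C#C[Zn]C | intermediate
4 | methyl (4S,5E)-4-hydroxyhept-5-en-2-ynoate | COC(=O)C#C[C@@H](O)/C=C/C | intermediate
5 | methyl (2E,4S,5E)-4-hydroxy-2-(hydroxymethyl)-3-iodohepta-2,5-dienoate (iodo diol ester) | COC(=O)/C(CO)=C(/I)[C@@H](O)/C=C/C | intermediate
6 | (5S)-3-(hydroxymethyl)-4-iodo-5-[(E)-prop-1-en-1-yl]furan-2(5H)-one | OCC1=C(I)[C@@H](OC1=O)/C=C/C | intermediate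
7 | [(5S)-4-iodo-2-oxo-5-[(E)-prop-1-en-1-yl]-2,5-dihydrofuran-3-yl]methyl acetate | CC(=O)OCC1=C(I)[C@@H](OC1=O)/C=C/C | intermediate
8 | 3-methylideneoxolan-2-one (α-methylene-γ-butyrolactone) | C=C1CCOC1=O | starting material
9 | (3S)-3-methyloxolan-2-one | O=C1[C@@H](C)CCO1 | intermediate
10 | 4-bromo-2-methylbut-1-ene | C=C(C)CCBr | starting material
11 | (3-methylbut-3-en-1-yl)magnesium bromide (Grignard reagent) | C=C(C)CC[Mg]Br | intermediate
12 | (3S)-1-hydroxy-3,7-dimethyloct-7-en-4-one | C=C(C)CCC(=O)[C@@H](C)CCO | intermediate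
13 | (3S)-3,7-dimethyl-4-oxooct-7-enal | C=C(C)CCC(=O)[C@@H](C)CC=O | intermediate
14 | [(5S)-4-[(1R,3S)-1-hydroxy-3,7-dimethyl-4-oxooct-7-en-1-yl]-2-oxo-5-[(E)-prop-1-en-1-yl]-2,5-dihydrofuran-3-yl]methyl acetate | CC(=O)OCC1=C([C@@H](OC1=O)/C=C/C)[C@H](O)C[C@H](C)C(=O)CCC(C)=C | intermediate
15 | (1R,3S)-1-[(2S)-4-(acetoxymethyl)-5-oxo-2-[(E)-prop-1-en-1-yl]-2,5-dihydrofuran-3-yl]-3,7-dimethyl-4-oxooct-7-en-1-yl 3-methylbut-2-enoate | CC(=O)OCC1=C([C@@H](OC1=O)/C=C/C)[C@H](OC(=O)C=C(C)C)C[C@H](C)C(=O)CCC(C)=C | intermediate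
16 | (4Z,6S,8R,10S)-13-acetoxy-8-(3-methylbut-2-enoyloxy)-1-oxogermacra-4,7(11)-dien-12,6-olide | CC(=O)OCC1=C2[C@@H](OC1=O)/C=C(C)\CCC(=O)[C@@H](C)C[C@H]2OC(=O)C=C(C)C | intermediate
17 | C1 spiro-dioxirane of 16: (4Z,6S,8R,10S)-13-acetoxy-1,1-epidioxy-8-(3-methylbut-2-enoyloxy)germacra-4,7(11)-dien-12,6-olide | CC(=O)OCC1=C2[C@@H](OC1=O)/C=C(C)\CCC3(OO3)[C@@H](C)C[C@H]2OC(=O)C=C(C)C | intermediate
18 | (4S,5R,6R,8R,10S)-13-acetoxy-4,5-epoxy-8-(3-methylbut-2-enoyloxy)-1-oxogermacr-7(11)-en-12,6-olide (CNP0220542.1) | CC(=O)OCC1=C2[C@@H](OC1=O)[C@H]1O[C@@]1(C)CCC(=O)[C@@H](C)C[C@H]2OC(=O)C=C(C)C | target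

## Step count and risks

Total steps: 10. Longest linear sequence: 7 steps (steps 1–3 then 7–10; the branch 4–6 then 7–10 is equally long).

The three steps most likely to fail:

Step 7 (C8 configuration in the Ni/Cr coupling). The coupling itself is dependable, but ligand control over the new carbinol next to a tetrasubstituted cyclic alkenyl group is not assured. The fallback sets out from 7 and 13: run the coupling without chiral ligand (CrCl2, catalytic NiCl2, DMSO, rt) and separate 14 from its C8 epimer [(5S)-4-[(1S,3S)-1-hydroxy-3,7-dimethyl-4-oxooct-7-en-1-yl]-2-oxo-5-[(E)-prop-1-en-1-yl]-2,5-dihydrofuran-3-yl]methyl acetate F1. Compound 14 goes through step 8 unchanged. F1 is esterified under Mitsunobu conditions (3-methylbut-2-enoic acid, PPh3, DIAD, THF, 0 °C), which forms the C8–O bond with inversion. Both streams come back to the route at 15.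

Step 9 (ring-closing metathesis to the ten-membered ring). Ring strain, oligomerisation and the sluggish 1,1-disubstituted olefin may defeat ring closure. The fallback sets out from 7 and 13 and swaps the order of the two C–C unions. Cross-metathesis of 7 with excess 13 (same ruthenium catalyst, CH2Cl2, 40 °C) gives the trisubstituted olefin as an E/Z mixture, from which the 4Z seco iodo aldehyde [(5S)-5-[(1Z,6S)-2,6-dimethyl-5,8-dioxooct-1-en-1-yl]-4-iodo-2-oxo-2,5-dihydrofuran-3-yl]methyl acetate F2 is separated. An intramolecular Nozaki–Hiyama–Kishi reaction (CrCl2, catalytic NiCl2, the step 7 ligand, THF, 2 mM) then closes the ring at C7–C8 to the macrocyclic alcohol (4Z,6S,8R,10S)-13-acetoxy-8-hydroxy-1-oxogermacra-4,7(11)-dien-12,6-olide F3. Steglich esterification as in step 8 comes back to the route at 16.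

Step 10 (the new transannular dioxirane epoxidation). The short C2–C3 tether may not let the dioxirane oxygen reach the olefin, Baeyer–Villiger oxidation of the ketone may compete, or background attack by KHSO5 on the outer face may give the other epoxide. The fallback uses known halohydrin chemistry and sets out from 16. NBS in aqueous acetone at 0 °C places bromine on the open face, and water (or the C1 carbonyl oxygen, then water) opens the bromonium at the tertiary C4 from the inner face. This gives the bromohydrin (4S,5S,6R,8R,10S)-13-acetoxy-5-bromo-4-hydroxy-8-(3-methylbut-2-enoyloxy)-1-oxogermacr-7(11)-en-12,6-olide F4, which may rest as its 1,4-hemiketal. K2CO3 in acetone at rt then closes the epoxide by attack of the C4 oxygen on C5 with inversion, coming back to the route at 18.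

## Further compounds

F1 | step 7 | [(5S)-4-[(1S,3S)-1-hydroxy-3,7-dimethyl-4-oxooct-7-en-1-yl]-2-oxo-5-[(E)-prop-1-en-1-yl]-2,5-dihydrofuran-3-yl]methyl acetate | CC(=O)OCC1=C([C@@H](OC1=O)/C=C/C)[C@@H](O)C[C@H](C)C(=O)CCC(C)=C
F2 | step 9 | [(5S)-5-[(1Z,6S)-2,6-dimethyl-5,8-dioxooct-1-en-1-yl]-4-iodo-2-oxo-2,5-dihydrofuran-3-yl]methyl acetate | CC(=O)OCC1=C(I)[C@@H](OC1=O)/C=C(C)\CCC(=O)[C@@H](C)CC=O
F3 | step 9 | (4Z,6S,8R,10S)-13-acetoxy-8-hydroxy-1-oxogermacra-4,7(11)-dien-12,6-olide | CC(=O)OCC1=C2[C@@H](OC1=O)/C=C(C)\CCC(=O)[C@@H](C)C[C@H]2O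
F4 | step 10 | (4S,5S,6R,8R,10S)-13-acetoxy-5-bromo-4-hydroxy-8-(3-methylbut-2-enoyloxy)-1-oxogermacr-7(11)-en-12,6-olide | CC(=O)OCC1=C2[C@@H](OC1=O)[C@H](Br)[C@](O)(C)CCC(=O)[C@@H](C)C[C@H]2OC(=O)C=C(C)C
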